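The route rests on the C5–C6 bond of the seven-membered ring, between the cyclobutane methine C5 and the gem-dimethyl carbon C6. The cyclobutane and the six-membered ring are made first, by an intramolecular vinylketene–alkene [2+2] cycloaddition that delivers C5 as a cyclobutanone carbon. In the key step an iron hydride transfers a hydrogen atom to an isopropenyl group; the tertiary C6 radical closes the seven-membered ring onto the C5 tosylhydrazone, and loss of sulfinate and N2 leaves C5–H. The step exploits the quaternary C6 next to C5: the alkene CH2 becomes the second methyl. Its precursor is the bicyclic hydrazone whose quaternary carbon C10 carries the complete anti-1,3-diol diester chain.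

Key step: step 14

Numbering: longipinane numbering is used for the target and for the carbons that become it: C1 = ring ketone carbon, C2=C3 (C3 carries CH3), C4 and C11 = bridgeheads shared by the cyclobutane (C4–C5–C11–C10) and the six-membered ring (C1–C2–C3–C4–C5–C11), C10 = quaternary C–CH3, C6 = CMe2, C7 = CH–O(senecioate), C8 = CH2, C9 = CH–O(isovalerate); the seven-membered ring is C5–C6–C7–C8–C9–C10–C11.
Assumption: the chiral reagents of steps 4 and 10 are taken to induce in the sense stated there (Si-face and Re-face addition); should either induce the opposite sense, its antipode is used.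

Step 1
Reactants: 1 benzyl prop-2-yn-1-yl ether
Product: 3 (E)-4-(benzyloxy)-3-methylbut-2-en-1-ol, via alkenylalane 2 (not isolated)
Conditions: Me3Al, Cp2ZrCl2 (cat.), CH2Cl2, 0 °C → rt; then n-BuLi, (CH2O)n, THF, −78 °C → rt; aq. HCl work-up
Reagents that add atoms: trimethylaluminium C[Al](C)C; paraformaldehyde (as formaldehyde) C=O
Why: Zirconium-catalysed syn-methylalumination of the terminal alkyne puts CH3 on the internal carbon and aluminium on the terminal one, and hydroxymethylation of the derived alkenylaluminate with retention fixes the E geometry (CH3 cis to the new CH2OH) that later sets C10.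

Step 2
Reactants: 3 (E)-4-(benzyloxy)-3-methylbut-2-en-1-ol
Product: 4 (E)-4-(benzyloxy)-3-methylbut-2-enal
Conditions: MnO2, CH2Cl2, rt
Reagents that add atoms: none
Why: Allylic oxidation of a primary allylic alcohol with MnO2 stops at the enal and should not isomerise the double bond.

Step 3
Reactants: 5 ethyl 3-methylbut-2-enoate
Product: 6 tert-butyl[(1-ethoxy-3-methylbuta-1,3-dien-1-yl)oxy]dimethylsilane
Conditions: LiN(i-Pr)2, THF, −78 °C; then t-BuMe2SiCl, DMPU
Reagents that add atoms: tert-butyl(chloro)dimethylsilane CC(C)(C)[Si](C)(C)Cl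
Why: γ-Deprotonation of the senecioate and O-silylation of the extended enolate give the silyl dienol ether that serves as vinylogous nucleophile (ketene acetal geometry is of no consequence).

Step 4
Reactants: 4 (E)-4-(benzyloxy)-3-methylbut-2-enal; 6 tert-butyl[(1-ethoxy-3-methylbuta-1,3-dien-1-yl)oxy]dimethylsilane
Product: 8 ethyl (2E,5S,6E)-8-(benzyloxy)-5-hydroxy-3,7-dimethylocta-2,6-dienoate, via trichlorosilyl aldolate 7 (not isolated)
Conditions: SiCl4, (S,S)-bisphosphoramide catalyst [1,5-pentanediyl-linked bis-phosphoramide of (S)-N,N′-dimethyl-1,1′-binaphthyl-2,2′-diamine] (5 mol%), i-Pr2NEt (cat.), CH2Cl2, −78 °C; aq. NaHCO3 work-up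
Reagents that add atoms: none
Why: Lewis-base-catalysed vinylogous Mukaiyama aldol addition in which the chiral phosphoramide-bound trichlorosilyl cation activates the enal and the dienol ether attacks through its γ-carbon on the Si face, setting the 5S carbinol (future C1) under catalyst control and giving the 2E enoate.

Step 5
Reactants: 8 ethyl (2E,5S,6E)-8-(benzyloxy)-5-hydroxy-3,7-dimethylocta-2,6-dienoate
Product: 9 ethyl (2E,5S,6E)-8-(benzyloxy)-5-[(tert-butyldimethylsilyl)oxy]-3,7-dimethylocta-2,6-dienoate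
Conditions: t-BuMe2SiCl, imidazole, DMF, rt
Reagents that add atoms: tert-butyl(chloro)dimethylsilane CC(C)(C)[Si](C)(C)Cl
Why: Silylation of the secondary allylic alcohol under neutral conditions; the bulky silyl ether is the stereocontrolling group of the cycloaddition in step 7.

Step 6
Reactants: 9 ethyl (2E,5S,6E)-8-(benzyloxy)-5-[(tert-butyldimethylsilyl)oxy]-3,7-dimethylocta-2,6-dienoate
Product: 10 (2E,5S,6E)-8-(benzyloxy)-5-[(tert-butyldimethylsilyl)oxy]-3,7-dimethylocta-2,6-dienoic acid
Conditions: LiOH, THF–MeOH–H2O, 45 °C; then aq. HCl to pH 3 at 0 °C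
Reagents that add atoms: lithium hydroxide [Li+].[OH-]
Why: Saponification of the ethyl ester; the secondary silyl ether and the benzyl ether are stable to LiOH and to the brief cold acidification.

Step 7
Reactants: 10 (2E,5S,6E)-8-(benzyloxy)-5-[(tert-butyldimethylsilyl)oxy]-3,7-dimethylocta-2,6-dienoic acid
Product: 13 (1R,2S,5R,7R)-7-[(benzyloxy)methyl]-2-[(tert-butyldimethylsilyl)oxy]-7-methyl-4-methylidenebicyclo[3.1.1]heptan-6-one, via acid chloride 11 (not isolated), via vinylketene 12 (not isolated)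
Conditions: 1-chloro-N,N,2-trimethylprop-1-en-1-amine, CH2Cl2, 0 °C → rt; then slow addition to Et3N, toluene, reflux (high dilution)
Reagents that add atoms: none
Why: Neutral acid chloride formation, γ-dehydrochlorination to the vinylketene and crossed intramolecular ketene–alkene [2+2] cycloaddition (ketene carbonyl carbon to the CH terminus, ketene α-carbon to the disubstituted terminus) build the cyclobutane and the six-membered ring at once; the E alkene places the C10 methyl syn to the three-carbon bridge, and the C1 silyloxy group, which prefers the outside, pseudo-equatorial position in the forming six-membered ring, should direct the ketene to the alkene face that gives C4, C10 and C11 as in the target.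

Step 8
Reactants: 13 (1R,2S,5R,7R)-7-[(benzyloxy)methyl]-2-[(tert-butyldimethylsilyl)oxy]-7-methyl-4-methylidenebicyclo[3.1.1]heptan-6-one
Product: 14 (1R,2S,4S,5R,7R)-2-[(tert-butyldimethylsilyl)oxy]-7-(hydroxymethyl)-4,7-dimethylbicyclo[3.1.1]heptan-6-one
Conditions: H2 (1 atm), Pd/C, EtOH, rt
Reagents that add atoms: none
Why: Heterogeneous hydrogenation saturates the exocyclic methylene from the face away from the C10 methyl (the C3 methyl should end syn to the C10 bridge; this centre is removed again in step 16, so its epimer would serve equally) and hydrogenolyses the benzyl ether in the same operation, which removes the only alkene that would interfere in step 14.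

Step 9
Reactants: 14 (1R,2S,4S,5R,7R)-2-[(tert-butyldimethylsilyl)oxy]-7-(hydroxymethyl)-4,7-dimethylbicyclo[3.1.1]heptan-6-one
Product: 15 (1R,2S,4S,5R,7R)-2-[(tert-butyldimethylsilyl)oxy]-4,7-dimethyl-6-oxobicyclo[3.1.1]heptane-7-carbaldehyde
Conditions: Dess–Martin periodinane, NaHCO3, CH2Cl2, 0 °C → rt
Reagents that add atoms: none
Why: Dess–Martin oxidation of the neopentyl primary alcohol to the non-enolisable C9 aldehyde under buffered, non-nucleophilic conditions that leave the cyclobutanone untouched.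

Step 10
Reactants: 15 (1R,2S,4S,5R,7R)-2-[(tert-butyldimethylsilyl)oxy]-4,7-dimethyl-6-oxobicyclo[3.1.1]heptane-7-carbaldehyde; 16 3-methylbut-3-en-2-one
Product: 18 (1R,2S,4S,5R,7R)-2-[(tert-butyldimethylsilyl)oxy]-7-[(1R)-1-hydroxy-4-methyl-3-oxopent-4-en-1-yl]-4,7-dimethylbicyclo[3.1.1]heptan-6-one, via enol borinate 17 (not isolated)
Conditions: 16, (−)-Ipc2BCl, Et3N, Et2O, −78 → 0 °C; then 15, −78 → −20 °C; MeOH, pH 7 buffer, then HN(CH2CH2OH)2 work-up (no peroxide)
Reagents that add atoms: none
Why: Boron aldol addition of the diisopinocampheylboron enolate of the methyl ketone through a closed six-membered transition state, in which the boron enolate should add to the aldehyde in preference to the hindered cyclobutanone; because the surroundings of C10 are almost symmetric, the substrate gives no bias and the reagent alone controls the new centre (Re-face attack, 9R).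

Step 11
Reactants: 18 (1R,2S,4S,5R,7R)-2-[(tert-butyldimethylsilyl)oxy]-7-[(1R)-1-hydroxy-4-methyl-3-oxopent-4-en-1-yl]-4,7-dimethylbicyclo[3.1.1]heptan-6-one; 19 3-methylbutanal
Product: 20 (1R,3R)-1-[(1R,2S,4S,5R,7R)-2-[(tert-butyldimethylsilyl)oxy]-4,7-dimethyl-6-oxobicyclo[3.1.1]heptan-7-yl]-3-hydroxy-4-methylpent-4-en-1-yl 3-methylbutanoate
Conditions: SmI2 (30 mol%), 19 (excess), THF, −10 °C
Reagents that add atoms: none
Why: Evans–Tishchenko reaction in which the samarium-bound hemiacetal formed from the C9 hydroxyl and isovaleraldehyde delivers hydride intramolecularly through a chair transition state to the C7 carbonyl, which sets the 1,3-anti alcohol (7R) and leaves the isovalerate on O9 in the same operation.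

Step 12
Reactants: 20 (1R,3R)-1-[(1R,2S,4S,5R,7R)-2-[(tert-butyldimethylsilyl)oxy]-4,7-dimethyl-6-oxobicyclo[3.1.1]heptan-7-yl]-3-hydroxy-4-methylpent-4-en-1-yl 3-methylbutanoate; 21 3-methylbut-2-enoyl chloride
Product: 22 (3R,5R)-5-[(1R,2S,4S,5R,7R)-2-[(tert-butyldimethylsilyl)oxy]-4,7-dimethyl-6-oxobicyclo[3.1.1]heptan-7-yl]-2-methyl-5-[(3-methylbutanoyl)oxy]pent-1-en-3-yl 3-methylbut-2-enoate
Conditions: 21, pyridine, CH2Cl2, 0 °C → rt
Reagents that add atoms: none
Why: Acylation of the unhindered allylic C7 alcohol with the acid chloride in pyridine, a base too weak to deconjugate the senecioyl group through its ketene.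

Step 13
Reactants: 22 (3R,5R)-5-[(1R,2S,4S,5R,7R)-2-[(tert-butyldimethylsilyl)oxy]-4,7-dimethyl-6-oxobicyclo[3.1.1]heptan-7-yl]-2-methyl-5-[(3-methylbutanoyl)oxy]pent-1-en-3-yl 3-methylbut-2-enoate
Product: 23 N-tosylhydrazone of 22 at the ring ketone (C5)
Conditions: TsNHNH2, EtOH, 40 °C
Reagents that add atoms: 4-methylbenzenesulfonohydrazide Cc1ccc(cc1)S(=O)(=O)NN
Why: Hydrazone condensation at the strained, electrophilic cyclobutanone, the only ketone in the molecule, installs the radical acceptor (C=N geometry is of no consequence).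

Step 14
Reactants: 23 N-tosylhydrazone of 22 at the ring ketone (C5)
Product: 26 (1S,3S,4S,5S,7R,9R,10R,11R)-1-[(tert-butyldimethylsilyl)oxy]longipinane-7,9-diyl 7-(3-methylbut-2-enoate) 9-(3-methylbutanoate), via sulfonylhydrazine adduct 24 (not isolated), via alkyldiazene 25 (not isolated)
Conditions: Fe(acac)3 (30 mol%), PhSiH3, EtOH, 60 °C, high dilution; then Et3N, reflux
Reagents that add atoms: none
Why: Fe(acac)3 and PhSiH3 generate an iron hydride that transfers a hydrogen atom to the CH2 terminus of the 1,1-disubstituted alkene (Markovnikov), giving the tertiary C6 radical and turning the methylene into the second methyl group; this nucleophilic radical adds to the C5 carbon of the sulfonylhydrazone, the stabilised hydrazinyl radical is reduced to the hydrazine 24, and heating with Et3N eliminates sulfinate to the alkyldiazene 25, which loses N2 to leave C5–H. The closest known reaction type is the hydrogen-atom-transfer reductive coupling of alkenes with ketone N-sulfonylhydrazones by iron hydrides, known in inter- and intramolecular form, combined with the diazene fragmentation of sulfonylhydrazine adducts. The seven-membered ring C5–C6–C7–C8–C9–C10–C11 is closed in the 7-exo-trig mode onto the exocyclic C=N bond. The only new stereocentre is C5, and the tether fixes it: the chain hangs from the C10 position that is cis-1,3 to C5 on the cyclobutane face opposite the three-carbon bridge, so C6 can bond only from that face and the hydrogen ends on the other, while C6 becomes a non-stereogenic CMe2. The step needs hydrogen-atom transfer to occur only at the isopropenyl group, which is secured because the top bridge is saturated and the senecioate alkene is electron-poor and trisubstituted, and it needs cyclisation to outrun reduction of the radical, which the cis-1,3 preorganisation, the high radical affinity of the C=N acceptor and high dilution should favour.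

Step 15
Reactants: 26 (1S,3S,4S,5S,7R,9R,10R,11R)-1-[(tert-butyldimethylsilyl)oxy]longipinane-7,9-diyl 7-(3-methylbut-2-enoate) 9-(3-methylbutanoate)
Product: 27 (1S,3S,4S,5S,7R,9R,10R,11R)-1-hydroxylongipinane-7,9-diyl 7-(3-methylbut-2-enoate) 9-(3-methylbutanoate)
Conditions: HF·pyridine, pyridine, THF, 0 °C → rt
Reagents that add atoms: none
Why: Fluoride-mediated desilylation of the secondary silyl ether; both carboxylic esters are stable to buffered HF·pyridine and no free hydroxyl is present that could accept a migrating acyl group.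

Step 16
Reactants: 27 (1S,3S,4S,5S,7R,9R,10R,11R)-1-hydroxylongipinane-7,9-diyl 7-(3-methylbut-2-enoate) 9-(3-methylbutanoate)
Product: 29 (4R,5S,7R,9R,10R,11R)-1-oxolongipin-2-ene-7,9-diyl 7-(3-methylbut-2-enoate) 9-(3-methylbutanoate) (CNP0214473.1), via saturated ketone 28 (not isolated)
Conditions: IBX, DMSO, rt, then 75 °C
Reagents that add atoms: none
Why: IBX oxidation of the secondary alcohol to ketone 28 followed by IBX-mediated dehydrogenation on warming; enolisation is possible only toward C2 because C11 is a bridgehead, so the C2=C3 double bond forms regioselectively and the temporary C3 stereocentre disappears.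

Compound list
1 | benzyl prop-2-yn-1-yl ether | C#CCOCc1ccccc1 | starting material
2 | (E)-[3-(benzyloxy)-2-methylprop-1-en-1-yl]dimethylalane | C[Al](C)/C=C(\C)COCc1ccccc1 | intermediate
3 | (E)-4-(benzyloxy)-3-methylbut-2-en-1-ol | OC/C=C(\C)COCc1ccccc1 | intermediate
4 | (E)-4-(benzyloxy)-3-methylbut-2-enal | O=C/C=C(\C)COCc1ccccc1 | intermediate
5 | ethyl 3-methylbut-2-enoate | CCOC(=O)C=C(C)C | starting material
6 | tert-butyl[(1-ethoxy-3-methylbuta-1,3-dien-1-yl)oxy]dimethylsilane | C=C(C)C=C(OCC)O[Si](C)(C)C(C)(C)C | intermediate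
7 | ethyl (2E,5S,6E)-8-(benzyloxy)-3,7-dimethyl-5-[(trichlorosilyl)oxy]octa-2,6-dienoate | CCOC(=O)/C=C(\C)C[C@H](O[Si](Cl)(Cl)Cl)/C=C(\C)COCc1ccccc1 | intermediate
8 | ethyl (2E,5S,6E)-8-(benzyloxy)-5-hydroxy-3,7-dimethylocta-2,6-dienoate | CCOC(=O)/C=C(\C)C[C@H](O)/C=C(\C)COCc1ccccc1 | intermediate
9 | ethyl (2E,5S,6E)-8-(benzyloxy)-5-[(tert-butyldimethylsilyl)oxy]-3,7-dimethylocta-2,6-dienoate | CCOC(=O)/C=C(\C)C[C@H](O[Si](C)(C)C(C)(C)C)/C=C(\C)COCc1ccccc1 | intermediate
10 | (2E,5S,6E)-8-(benzyloxy)-5-[(tert-butyldimethylsilyl)oxy]-3,7-dimethylocta-2,6-dienoic acid | OC(=O)/C=C(\C)C[C@H](O[Si](C)(C)C(C)(C)C)/C=C(\C)COCc1ccccc1 | intermediate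
11 | (2E,5S,6E)-8-(benzyloxy)-5-[(tert-butyldimethylsilyl)oxy]-3,7-dimethylocta-2,6-dienoyl chloride | ClC(=O)/C=C(\C)C[C@H](O[Si](C)(C)C(C)(C)C)/C=C(\C)COCc1ccccc1 | intermediate
12 | (5S,6E)-8-(benzyloxy)-5-[(tert-butyldimethylsilyl)oxy]-7-methyl-3-methylideneocta-1,6-dien-1-one (vinylketene) | O=C=CC(=C)C[C@H](O[Si](C)(C)C(C)(C)C)/C=C(\C)COCc1ccccc1 | intermediate
13 | (1R,2S,5R,7R)-7-[(benzyloxy)methyl]-2-[(tert-butyldimethylsilyl)oxy]-7-methyl-4-methylidenebicyclo[3.1.1]heptan-6-one | c1ccccc1COC[C@@]2(C)[C@@H]3[C@@H](O[Si](C)(C)C(C)(C)C)CC(=C)[C@H]2C3=O | intermediate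
14 | (1R,2S,4S,5R,7R)-2-[(tert-butyldimethylsilyl)oxy]-7-(hydroxymethyl)-4,7-dimethylbicyclo[3.1.1]heptan-6-one | OC[C@@]2(C)[C@@H]3[C@@H](O[Si](C)(C)C(C)(C)C)C[C@H](C)[C@H]2C3=O | intermediate
15 | (1R,2S,4S,5R,7R)-2-[(tert-butyldimethylsilyl)oxy]-4,7-dimethyl-6-oxobicyclo[3.1.1]heptane-7-carbaldehyde | O=C[C@@]2(C)[C@@H]3[C@@H](O[Si](C)(C)C(C)(C)C)C[C@H](C)[C@H]2C3=O | intermediate
16 | 3-methylbut-3-en-2-one | CC(=O)C(C)=C | starting material
17 | 3-methylbuta-1,3-dien-2-yl (−)-diisopinocampheylborinate (enol borinate of 16) | C=C(OB([C@@H]1C[C@@H]2C[C@H]([C@H]1C)C2(C)C)[C@@H]1C[C@@H]2C[C@H]([C@H]1C)C2(C)C)C(C)=C | intermediate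
18 | (1R,2S,4S,5R,7R)-2-[(tert-butyldimethylsilyl)oxy]-7-[(1R)-1-hydroxy-4-methyl-3-oxopent-4-en-1-yl]-4,7-dimethylbicyclo[3.1.1]heptan-6-one | C=C(C)C(=O)C[C@@H](O)[C@@]2(C)[C@@H]3[C@@H](O[Si](C)(C)C(C)(C)C)C[C@H](C)[C@H]2C3=O | intermediate
19 | 3-methylbutanal | CC(C)CC=O | starting material
20 | (1R,3R)-1-[(1R,2S,4S,5R,7R)-2-[(tert-butyldimethylsilyl)oxy]-4,7-dimethyl-6-oxobicyclo[3.1.1]heptan-7-yl]-3-hydroxy-4-methylpent-4-en-1-yl 3-methylbutanoate | C=C(C)[C@H](O)C[C@@H](OC(=O)CC(C)C)[C@@]2(C)[C@@H]3[C@@H](O[Si](C)(C)C(C)(C)C)C[C@H](C)[C@H]2C3=O | intermediate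
21 | 3-methylbut-2-enoyl chloride | CC(C)=CC(Cl)=O | starting material
22 | (3R,5R)-5-[(1R,2S,4S,5R,7R)-2-[(tert-butyldimethylsilyl)oxy]-4,7-dimethyl-6-oxobicyclo[3.1.1]heptan-7-yl]-2-methyl-5-[(3-methylbutanoyl)oxy]pent-1-en-3-yl 3-methylbut-2-enoate | C=C(C)[C@H](OC(=O)C=C(C)C)C[C@@H](OC(=O)CC(C)C)[C@@]2(C)[C@@H]3[C@@H](O[Si](C)(C)C(C)(C)C)C[C@H](C)[C@H]2C3=O | intermediate
23 | N-tosylhydrazone of 22 at the ring ketone (C5) | C=C(C)[C@H](OC(=O)C=C(C)C)C[C@@H](OC(=O)CC(C)C)[C@@]2(C)[C@@H]3[C@@H](O[Si](C)(C)C(C)(C)C)C[C@H](C)[C@H]2C3=NNS(=O)(=O)c1ccc(C)cc1 | intermediate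
24 | 26 carrying NH–NH–SO2C6H4CH3 at C5 (sulfonylhydrazine adduct) | CC(C)=CC(=O)O[C@@H]1C[C@@H](OC(=O)CC(C)C)[C@@]2(C)[C@@H]3[C@@H](O[Si](C)(C)C(C)(C)C)C[C@H](C)[C@H]2[C@]3(NNS(=O)(=O)c4ccc(C)cc4)C1(C)C | intermediate
25 | 26 carrying N=NH at C5 (alkyldiazene) | CC(C)=CC(=O)O[C@@H]1C[C@@H](OC(=O)CC(C)C)[C@@]2(C)[C@@H]3[C@@H](O[Si](C)(C)C(C)(C)C)C[C@H](C)[C@H]2[C@]3(N=N)C1(C)C | intermediate
26 | (1S,3S,4S,5S,7R,9R,10R,11R)-1-[(tert-butyldimethylsilyl)oxy]longipinane-7,9-diyl 7-(3-methylbut-2-enoate) 9-(3-methylbutanoate) | CC(C)=CC(=O)O[C@@H]1C[C@@H](OC(=O)CC(C)C)[C@@]2(C)[C@@H]3[C@@H](O[Si](C)(C)C(C)(C)C)C[C@H](C)[C@H]2[C@@H]3C1(C)C | intermediate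
27 | (1S,3S,4S,5S,7R,9R,10R,11R)-1-hydroxylongipinane-7,9-diyl 7-(3-methylbut-2-enoate) 9-(3-methylbutanoate) | CC(C)=CC(=O)O[C@@H]1C[C@@H](OC(=O)CC(C)C)[C@@]2(C)[C@@H]3[C@@H](O)C[C@H](C)[C@H]2[C@@H]3C1(C)C | intermediate
28 | (3S,4S,5S,7R,9R,10R,11R)-1-oxolongipinane-7,9-diyl 7-(3-methylbut-2-enoate) 9-(3-methylbutanoate) | CC(C)=CC(=O)O[C@@H]1C[C@@H](OC(=O)CC(C)C)[C@@]2(C)[C@@H]3C(=O)C[C@H](C)[C@H]2[C@@H]3C1(C)C | intermediate
29 | (4R,5S,7R,9R,10R,11R)-1-oxolongipin-2-ene-7,9-diyl 7-(3-methylbut-2-enoate) 9-(3-methylbutanoate) (CNP0214473.1) | CC(C)=CC(=O)O[C@@H]1C[C@@H](OC(=O)CC(C)C)[C@@]2(C)[C@@H]3C(=O)C=C(C)[C@H]2[C@@H]3C1(C)C | target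

Total step count: 16. Longest linear sequence: 15 steps (steps 1, 2 and 4 to 16; step 3 prepares the dienol ether).

Steps most likely to fail

1. Step 14. The tertiary C6 radical may be reduced by a second hydrogen-atom transfer, or lose a hydrogen atom back to alkene isomers, before the slow 7-exo closure takes place. The fallback sets out from 22 and returns to the route at 26. Cobalt-mediated hydrogen-atom-transfer hydrobromination of the isopropenyl group (Co(acac)2, t-BuOOH, Et3SiH, TsBr) would give the tertiary bromide F1. Condensation of its cyclobutanone with 1-amino-2-phenylaziridine would give the N-aziridinylimine F2. Slow addition of Bu3SnH with AIBN in refluxing benzene would then generate the C6 radical at a stannane concentration low enough for cyclisation onto the C=N carbon to win; loss of styrene and N2 and hydrogen transfer from the stannane to the C5 radical would give 26.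

2. Step 7. The alkene, deactivated by two allylic oxygen substituents, may react too slowly, so that the ketene dimerises, or the C1 silyloxy group may discriminate the two alkene faces insufficiently. The fallback sets out from 9 and returns to the route at 14. Copper hydride conjugate reduction (CuCl, NaOt-Bu, (R)-p-Tol-BINAP, polymethylhydrosiloxane; ligand antipode chosen for the 3S ester) would give the saturated ester F3, and aminolysis with pyrrolidine and Me3Al would give the pyrrolidine amide F4. Tf2O and 2,4,6-collidine in refluxing 1,2-dichloroethane would generate the more electrophilic keteniminium salt, whose intramolecular [2+2] cycloaddition and aqueous NaHCO3 hydrolysis would give the cyclobutanone F5, the benzyl ether of 14. Hydrogenolysis (H2, Pd/C) would give 14.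

3. Step 10. Reagent control by the isopinocampheyl groups may give too little facial selectivity at the unbiased C9 aldehyde, or the enolate may add to the cyclobutanone as well. The fallback sets out from 15 and returns to the route at 18. The acetate aldol addition of the titanium enolate of (S)-N-acetyl-4-isopropyl-1,3-thiazolidine-2-thione (TiCl4, i-Pr2NEt; auxiliary antipode chosen for 9R) would give the aldol adduct F6 under auxiliary control. Ethanethiol with K2CO3 would displace the auxiliary to give the S-ethyl thioester F7. A Liebeskind–Srogl coupling with prop-1-en-2-ylboronic acid (Pd2(dba)3, tri(2-furyl)phosphine, Cu(O2C-C4H3S) (copper thiophene-2-carboxylate), THF) would install the isopropenyl ketone under neutral conditions that spare the cyclobutanone and give 18.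

Further compounds
F1 | step 14 | 22 with the isopropenyl group converted into 2-bromopropan-2-yl (tertiary C6 bromide) | CC(C)(Br)[C@H](OC(=O)C=C(C)C)C[C@@H](OC(=O)CC(C)C)[C@@]2(C)[C@@H]3[C@@H](O[Si](C)(C)C(C)(C)C)C[C@H](C)[C@H]2C3=O
F2 | step 14 | N-(2-phenylaziridin-1-yl)imine of F1 at the ring ketone (aziridine centre racemic) | CC(C)(Br)[C@H](OC(=O)C=C(C)C)C[C@@H](OC(=O)CC(C)C)[C@@]2(C)[C@@H]3[C@@H](O[Si](C)(C)C(C)(C)C)C[C@H](C)[C@H]2C3=NN1CC1c1ccccc1
F3 | step 7 | ethyl (3S,5S,6E)-8-(benzyloxy)-5-[(tert-butyldimethylsilyl)oxy]-3,7-dimethyloct-6-enoate | CCOC(=O)C[C@@H](C)C[C@H](O[Si](C)(C)C(C)(C)C)/C=C(\C)COCc1ccccc1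
F4 | step 7 | 1-[(3S,5S,6E)-8-(benzyloxy)-5-[(tert-butyldimethylsilyl)oxy]-3,7-dimethyloct-6-enoyl]pyrrolidine | O=C(C[C@@H](C)C[C@H](O[Si](C)(C)C(C)(C)C)/C=C(\C)COCc1ccccc1)N1CCCC1
F5 | step 7 | (1R,2S,4S,5R,7R)-7-[(benzyloxy)methyl]-2-[(tert-butyldimethylsilyl)oxy]-4,7-dimethylbicyclo[3.1.1]heptan-6-one | c1ccccc1COC[C@@]2(C)[C@@H]3[C@@H](O[Si](C)(C)C(C)(C)C)C[C@H](C)[C@H]2C3=O
F6 | step 10 | (3R)-3-hydroxy-3-[bicyclic ketone of 15]-1-[(4S)-4-isopropyl-2-thioxo-1,3-thiazolidin-3-yl]propan-1-one | S=C1SC[C@H](C(C)C)N1C(=O)C[C@@H](O)[C@@]2(C)[C@@H]3[C@@H](O[Si](C)(C)C(C)(C)C)C[C@H](C)[C@H]2C3=O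
F7 | step 10 | S-ethyl (3R)-3-hydroxy-3-[bicyclic ketone of 15]propanethioate | CCSC(=O)C[C@@H](O)[C@@]2(C)[C@@H]3[C@@H](O[Si](C)(C)C(C)(C)C)C[C@H](C)[C@H]2C3=O
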